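## Retrosynthetic overview

1. Target 13 comes from 12 by cleavage of the two phenol benzyl ethers. The bicycle is numbered C1(=O)–O2–C3(aryl)–C3a–C4H2–O5–C6(aryl)–C6a.
2. Key disconnection: C4–C3a and C6–C6a of the tetrahydrofuran ring (C3a, C4, O5, C6, C6a) in one retro-[3+2] step. This gives the aryl carbonyl ylide 11 (C4–O5–C6) and the (S)-butenolide 6.
3. Enabling feature: C4–O5–C6 is a three-atom C–O–C unit whose two carbons sit on C3a and C6a, the β- and α-carbons of the lactone carbonyl C1, and the aryl-bearing C3 lies next to C3a. The one centre set by catalysis (C3) can therefore relay C3a, C6a and C6 in a single event.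
4. 6 comes from syringaldehyde (benzylation, zinc-catalysed asymmetric addition of methyl propiolate, Z-semihydrogenation and lactonisation). 11 comes from O-benzylvanillin through acetal 9 and α-chloro ether 10.
5. Ring order: γ-lactone ring first (step 3), tetrahydrofuran ring last (step 6).

Key step: step 6

Assumption: the (S,S)-ProPhenol–zinc catalyst is taken to deliver the alkynyl group to the Si face of aldehyde 2 (R carbinol); if the first run shows the opposite sense, the (R,R)-ligand is used and nothing else changes.

## Route

Step 1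
Reactants: 1 syringaldehyde
Product: 2 4-(benzyloxy)-3,5-dimethoxybenzaldehyde
Conditions: BnBr (1.2 equiv), K2CO3 (2 equiv), DMF, 60 °C
Reagents that add atoms: benzyl bromide, BrCc1ccccc1
Why: Williamson etherification of the acidic para-formyl phenol should be clean, and the benzyl ether is chosen because it survives organozinc reagents, Lindlar hydrogenation, mild acid and fluoride.

Step 2
Reactants: 2 4-(benzyloxy)-3,5-dimethoxybenzaldehyde; 3 methyl propiolate (3 equiv)
Product: 4 methyl (R)-4-[4-(benzyloxy)-3,5-dimethoxyphenyl]-4-hydroxybut-2-ynoate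
Conditions: (S,S)-ProPhenol (10 mol %), Ph3PO (20 mol %), Me2Zn (3 equiv), toluene, 4 °C; aq NH4Cl
Reagents that add atoms: none
Why: Zinc–ProPhenol-catalysed asymmetric alkynylation of an aryl aldehyde with the zinc acetylide of methyl propiolate, in which the dinuclear zinc catalyst selects the Si face of the aldehyde and so sets the R carbinol centre, the only centre in the route set by a chiral catalyst.

Step 3
Reactants: 4 methyl (R)-4-[4-(benzyloxy)-3,5-dimethoxyphenyl]-4-hydroxybut-2-ynoate
Product: 6 (S)-5-[4-(benzyloxy)-3,5-dimethoxyphenyl]furan-2(5H)-one, via Z-hydroxy enoate 5 (not isolated)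
Conditions: H2 (1 atm), Lindlar catalyst, quinoline, EtOAc, rt; then PPTS (cat.), CH2Cl2, rt
Reagents that add atoms: none
Why: Lindlar semihydrogenation gives the Z-enoate, whose hydroxyl group then lactonises by intramolecular transesterification; the carbinol centre is not touched (its descriptor changes from R to S only because the CIP priorities change) and the poisoned catalyst leaves the benzyl ether intact.

Step 4
Reactants: 7 4-(benzyloxy)-3-methoxybenzaldehyde; 8 (trimethylsilyl)methanol (2.5 equiv)
Product: 9 1-(benzyloxy)-4-{bis[(trimethylsilyl)methoxy]methyl}-2-methoxybenzene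
Conditions: PPTS (cat.), benzene, reflux, Dean–Stark trap
Reagents that add atoms: none
Why: Acid-catalysed acetalisation driven by azeotropic removal of water, which the electron-rich aldehyde and the acid-stable primary silylmethyl alcohol should undergo readily.

Step 5
Reactants: 9 1-(benzyloxy)-4-{bis[(trimethylsilyl)methoxy]methyl}-2-methoxybenzene
Product: 10 ({[4-(benzyloxy)-3-methoxyphenyl](chloro)methoxy}methyl)trimethylsilane (racemic; used crude after evaporation)
Conditions: AcCl (1.1 equiv), SOCl2 (cat.), CH2Cl2, 0 °C → rt; evaporation under argon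
Reagents that add atoms: acetyl chloride, CC(=O)Cl
Why: Cleavage of an acetal to an α-chloro ether by an acyl chloride, driven by ester formation and eased by the p-alkoxy-stabilised oxocarbenium ion; the new centre is racemic and is destroyed in step 6.

Step 6
Reactants: 6 (S)-5-[4-(benzyloxy)-3,5-dimethoxyphenyl]furan-2(5H)-one; 10 ({[4-(benzyloxy)-3-methoxyphenyl](chloro)methoxy}methyl)trimethylsilane (2.5 equiv)
Product: 12 (3S,3aR,6S,6aS)-3-[4-(benzyloxy)-3,5-dimethoxyphenyl]-6-[4-(benzyloxy)-3-methoxyphenyl]tetrahydro-1H,3H-furo[3,4-c]furan-1-one, via carbonyl ylide 11 (not isolated)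
Conditions: CsF (5 equiv, dried), MeCN, 0 °C → rt, 10 added over 4 h
Reagents that add atoms: none
Why: Fluoride attacks silicon of 10 while chloride leaves with help from the p-alkoxyphenyl group (silicon-based 1,3-elimination), which gives the carbonyl ylide 11, a 4π C–O–C dipole, and this adds across the C3=C4 bond of butenolide 6 in a suprafacial [π4s+π2s] 1,3-dipolar cycloaddition. The closest known reaction type is the fluoride-triggered generation of nonstabilised carbonyl ylides from 1-chloroalkyl (trimethylsilyl)methyl ethers and their [3+2] cycloaddition to electron-poor alkenes to give tetrahydrofurans, together with the anti-selective dipolar cycloadditions of 5-substituted 2(5H)-furanones. The tetrahydrofuran ring is closed by intermolecular [3+2] annulation, the two C–C bonds C4–C3a and C6–C6a being formed on the same face of the ring alkene, which makes the ring fusion cis. C3a and C6a are controlled by the aryl group at C5 of 6 (C3 of 12), which blocks its own face so that the dipole adds anti to it, and C6 is controlled by the ylide geometry (aryl in the outward E position) together with the exo approach, in which the ylide oxygen and the aryl group are turned away from the lactone ring, so that the aryl group ends trans to C1 on the convex face, as the analogous aryl azomethine ylides give 2,3-trans adducts. The step needs regioselectivity (CH2 end to the β-carbon), secured by the larger HOMO coefficient at the unsubstituted ylide carbon, the larger LUMO coefficient at the β-carbon and the fact that only the small CH2 end fits next to the C5 aryl group; it needs facial and exo selectivity as stated; and it needs the cycloaddition to outrun γ-deprotonation of 6 by fluoride, for which the poorly soluble CsF, the low temperature and the excess of slowly added 10 are chosen.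

Step 7
Reactants: 12 (3S,3aR,6S,6aS)-3-[4-(benzyloxy)-3,5-dimethoxyphenyl]-6-[4-(benzyloxy)-3-methoxyphenyl]tetrahydro-1H,3H-furo[3,4-c]furan-1-one
Product: 13 (3S,3aR,6S,6aS)-3-(4-hydroxy-3,5-dimethoxyphenyl)-6-(4-hydroxy-3-methoxyphenyl)tetrahydro-1H,3H-furo[3,4-c]furan-1-one
Conditions: H2 (1 atm), 10% Pd/C, EtOAc, rt, stopped after uptake of 2 equiv H2
Reagents that add atoms: none
Why: Hydrogenolysis of the two aryl benzyl ethers in a neutral solvent should be much faster than cleavage of the secondary benzylic C–O bonds of the lactone and ether rings, and no stereocentre is touched.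

## Compound list

1 | syringaldehyde (4-hydroxy-3,5-dimethoxybenzaldehyde) | COc1cc(C=O)cc(OC)c1O | starting material
2 | 4-(benzyloxy)-3,5-dimethoxybenzaldehyde | COc1cc(C=O)cc(OC)c1OCc1ccccc1 | intermediate
3 | methyl propiolate | COC(=O)C#C | starting material
4 | methyl (R)-4-[4-(benzyloxy)-3,5-dimethoxyphenyl]-4-hydroxybut-2-ynoate | O[C@H](c1cc(OC)c(OCc2ccccc2)c(OC)c1)C#CC(=O)OC | intermediate
5 | methyl (S,Z)-4-[4-(benzyloxy)-3,5-dimethoxyphenyl]-4-hydroxybut-2-enoate | O[C@H](c1cc(OC)c(OCc2ccccc2)c(OC)c1)/C=C\C(=O)OC | intermediate
6 | (S)-5-[4-(benzyloxy)-3,5-dimethoxyphenyl]furan-2(5H)-one | O=C1O[C@H](c2cc(OC)c(OCc3ccccc3)c(OC)c2)C=C1 | intermediate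
7 | 4-(benzyloxy)-3-methoxybenzaldehyde (O-benzylvanillin) | COc1cc(C=O)ccc1OCc1ccccc1 | starting material
8 | (trimethylsilyl)methanol | C[Si](C)(C)CO | starting material
9 | 1-(benzyloxy)-4-{bis[(trimethylsilyl)methoxy]methyl}-2-methoxybenzene | COc1cc(C(OC[Si](C)(C)C)OC[Si](C)(C)C)ccc1OCc1ccccc1 | intermediate
10 | ({[4-(benzyloxy)-3-methoxyphenyl](chloro)methoxy}methyl)trimethylsilane, racemic | COc1cc(C(Cl)OC[Si](C)(C)C)ccc1OCc1ccccc1 | intermediate
11 | (E)-carbonyl ylide, [4-(benzyloxy)-3-methoxybenzylidene]oxonium methylide | COc1cc(/C=[O+]/[CH2-])ccc1OCc1ccccc1 | intermediate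
12 | (3S,3aR,6S,6aS)-3-[4-(benzyloxy)-3,5-dimethoxyphenyl]-6-[4-(benzyloxy)-3-methoxyphenyl]tetrahydro-1H,3H-furo[3,4-c]furan-1-one | COc1cc([C@H]2OC[C@H]3[C@@H]2C(=O)O[C@@H]3c2cc(OC)c(OCc4ccccc4)c(OC)c2)ccc1OCc1ccccc1 | intermediate
13 | (3S,3aR,6S,6aS)-3-(4-hydroxy-3,5-dimethoxyphenyl)-6-(4-hydroxy-3-methoxyphenyl)tetrahydro-1H,3H-furo[3,4-c]furan-1-one | COc1cc([C@H]2OC[C@H]3[C@@H]2C(=O)O[C@@H]3c2cc(OC)c(O)c(OC)c2)ccc1O | target

## Step count and risks

Total step count: 7. Longest linear sequence: 5 steps (steps 1, 2, 3, 6, 7); the ylide branch (steps 4, 5) joins at step 6.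

**Step 6 (most likely to fail).** The cycloaddition may show incomplete exo, facial or regiochemical control. The configuration at C5 of 6 may erode through reversible γ-deprotonation by fluoride before the dipole is trapped. The ylide may also electrocyclise to the aryl oxirane faster than it adds.

The fallback is a stepwise, tethered closure of the same tetrahydrofuran ring. It sets out from 6 (and uses 10) and comes back at 12.
- Benzophenone-sensitised photoaddition of methanol to 6 (MeOH, hν 350 nm, rt) should add the hydroxymethyl radical to the β-carbon anti to the aryl group and give the hydroxymethyl lactone F1.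
- O-Alkylation of F1 with chloro ether 10 (iPr2NEt, CH2Cl2, 0 °C) should give the mixed acetal F2.
- LiHMDS/TMSCl (THF, −78 °C) should convert F2 into the silyl ketene acetal F3.
- TMSOTf (CH2Cl2, −78 → 0 °C) should ionise the acetal of F3 to the oxocarbenium ion, which is captured by the ketene acetal in an intramolecular Mukaiyama-type addition to give 12.
- The tether enforces the cis ring fusion, and the aryl group at C6 should settle exo under the reversible Lewis-acid conditions.

**Step 7.** Hydrogenolysis may run on into the benzylic C3–O2 bond of the lactone and the C6–O5 bond of the ether ring. The fallback sets out from 12 and gives 13 directly: non-reductive debenzylation with BCl3 in the presence of pentamethylbenzene as benzyl-cation scavenger (CH2Cl2, −78 °C). It forms no new isolated compound, and any reversible ionisation at C6 should re-close to the same exo isomer.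

**Step 2.** Facial selectivity in the alkynylation may be insufficient or of the opposite sense with this electron-rich aldehyde, and the propiolate may oligomerise under the zinc base. The fallback replaces catalytic C–C bond formation by enzymatic resolution and ring-closing metathesis. It sets out from 2 and comes back at 6.
- Vinylmagnesium bromide (THF, −78 °C) should give the racemic allylic alcohol F4.
- Lipase-catalysed acylation (immobilised Candida antarctica lipase B, vinyl acetate, MTBE, rt), which acylates the R enantiomer of 1-arylalkanols, should leave the (S)-alcohol F5 beside the (R)-acetate F6.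
- Acryloyl chloride and iPr2NEt (CH2Cl2, 0 °C) should give the (S)-acrylate F7.
- Ring-closing metathesis (second-generation Ru–NHC catalyst, CH2Cl2, 40 °C) should close the butenolide 6.

## Further compounds

F1 | step 6 | (4R,5S)-5-[4-(benzyloxy)-3,5-dimethoxyphenyl]-4-(hydroxymethyl)dihydrofuran-2(3H)-one | OC[C@H]1CC(=O)O[C@@H]1c1cc(OC)c(OCc2ccccc2)c(OC)c1
F2 | step 6 | (4R,5S)-5-[4-(benzyloxy)-3,5-dimethoxyphenyl]-4-({[4-(benzyloxy)-3-methoxyphenyl][(trimethylsilyl)methoxy]methoxy}methyl)dihydrofuran-2(3H)-one, acetal epimers | C[Si](C)(C)COC(OC[C@H]1CC(=O)O[C@@H]1c1cc(OC)c(OCc2ccccc2)c(OC)c1)c1ccc(OCc2ccccc2)c(OC)c1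
F3 | step 6 | silyl ketene acetal of F2, {[(4R,5S)-5-aryl-4-(acetal-oxymethyl)-4,5-dihydrofuran-2-yl]oxy}trimethylsilane | C[Si](C)(C)COC(OC[C@H]1C=C(O[Si](C)(C)C)O[C@@H]1c1cc(OC)c(OCc2ccccc2)c(OC)c1)c1ccc(OCc2ccccc2)c(OC)c1
F0 | step 7 | none | none
F4 | step 2 | rac-1-[4-(benzyloxy)-3,5-dimethoxyphenyl]prop-2-en-1-ol | OC(c1cc(OC)c(OCc2ccccc2)c(OC)c1)C=C
F5 | step 2 | (S)-1-[4-(benzyloxy)-3,5-dimethoxyphenyl]prop-2-en-1-ol | O[C@H](c1cc(OC)c(OCc2ccccc2)c(OC)c1)C=C
F6 | step 2 | (R)-1-[4-(benzyloxy)-3,5-dimethoxyphenyl]prop-2-en-1-yl acetate | CC(=O)O[C@@H](c1cc(OC)c(OCc2ccccc2)c(OC)c1)C=C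
F7 | step 2 | (S)-1-[4-(benzyloxy)-3,5-dimethoxyphenyl]prop-2-en-1-yl acrylate | C=CC(=O)O[C@H](c1cc(OC)c(OCc2ccccc2)c(OC)c1)C=C
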